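X, the solid charged here, reacts after entering solution as E, and the rate of that entry holds the argument together.

    E ⇌ L (K1 = 0.36, k1 = 0.45 /min)
    E → D (k2 = 0.18 /min)
    X ⇌ E, rate k3*(cs3 - [E]) while solid is left; crystals form when [E] > cs3 (cs3 = 0.12 M, k3 = 0.11 /min)
    E + D → E.D (k4 = 1.3 /M/min)
    L → G (k5 = 5.1 /min)

| flask | X | time |
|---|---|---|
| east | 0.050 M | 3.0 min |
| north-west | 0.10 M | 3.0 min |
| south-west | 0.20 M | 3.0 min |
| west | 0.40 M | 3.0 min |
| north | 0.80 M | 3.0 min |

- percent here means X units held: one E.D counts as two
- X is a solid; its amount is given per volume of the solution
- at the start none of X is in solution
- "hardly changes" means that all values lie within two and a half points (for a concentration: within two and a half percent of the largest)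
- run time (east): 3.0 min

- share of D in all that became D or G or E.D for east, north-west, south-west, west, north, in this order
- the shape of the row from first to last (hardly changes / falls, then rises / rises, then falls / rises all the way / falls all the way)

Take east and climb from the quick end of the ladder of half-lives. L goes first: the step L → G alone gives it 0.14 min, shorter than the 0.408 min in which E ⇌ L relaxes both ways together. So L is a brief passage between E and G. Next comes E, with 1.5 min by the forward step to L alone and 3.9 min by E → D alone, and the way to L is the busier exit. Yet not every L goes on, since 80.3% passes to G and the rest returns to E.

My own reckoning of the selectivity between the two exits needs no integration, because [E] stands in both and cancels. The share of D comes to 33.2%. The loss of E to E.D lies higher on the ladder: even with [D] as high as the bound below, the half-life of E by that step is 13.5 min, longer than the run, so I leave it out.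

The approach of [E] to the solubility by dissolution alone has a half-life of 6.30 min, also longer than the run. While solid is left, its rate is greatest at empty solution, where the coefficient times the solubility gives 0.01320 M/min. Over 3.0 min that makes 0.0396 M: the dissolution ceiling, the upper bound on X entering solution in the run. It lies below the solubility, so no crystals form. It also lies below the smallest charge, 0.050 M, so solid lasts through the run in every flask. While solid lasts, the feed is zero order in X, so I expect identical flasks and a flat row at my share.

The forecast, 34.1% at each point and hardly changes, holds that “solid remains in every run and all five runs are identical”, and its share stands above mine.

The flasks give 34.1% in east and 34.1% in north, and the row hardly changes, 0.90 percentage points above my share. East at 3.00 min still holds 28.3% of its X as solid, which puts 0.0358 M through solution, below the ceiling of 0.0396 M. Over 30.0 min the ceiling grows to 0.396 M, and west, charged with 0.40 M, then holds 15.8% as solid, so 0.337 M has dissolved.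

The numbers of this flask are those of an exercise; the flask was simulated.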